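The incoming ligand is the charge that differs between these recipes, so the first question is how much of it each recipe offers.

| setting | teal | red | cedar | maple |
|---|---|---|---|---|
| starting complex | 24 mM | 24 mM | 24 mM | 24 mM |
| incoming ligand | 3.1 equiv | 3.7 equiv | 4.00 equiv | 2.50 equiv |
| remark | run made earlier | run made earlier |  |  |
| time |  |  | 8.0 h | 8.0 h |

Teal, red, cedar and maple share 24 mM of starting complex and differ in equivalents and time. The mean of c(incoming ligand) multiplied by the time is the ligand exposure. If each exchange is first order in c(incoming ligand), runs at equal exposure should stand alike. Maple's charge, held for its whole time, gives 480 mM·h, and this is its charged ligand exposure. But the ligand is consumed, so the charge overstates the mean.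

| run | time / h | complex with two exchanged / % |
|---|---|---|
| teal | 0.417 | 0 |
| teal | 0.833 | 3 |
| teal | 1.50 | 6 |
| teal | 3.00 | 15 |
| teal | 6.00 | 21 |
| red | 0.500 | 6 |
| red | 1.33 | 7 |
| red | 2.50 | 20 |
| red | 4.00 | 19 |
| red | 6.00 | 15 |

(readings scatter by 2 percentage points)

- the numbers in the tables scatter by 2 percentage points (one standard deviation)

On the same reckoning, teal's last reading stands at 446 mM·h and shows 21 %. Red's last reading stands at 533 mM·h and shows 15 %. Maple lies above teal and below red, so a straight line between the two readings gives 18.7 %, give or take the scatter. The readings show one species, so exposure ranks nothing.

1. which of these holds the largest part of the starting complex at the end of cedar (complex with one exchanged / complex with four exchanged / complex with three exchanged / starting complex / complex with two exchanged)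
2. which of these holds the largest part of the starting complex at the end of maple (complex with one exchanged / complex with four exchanged / complex with three exchanged / starting complex / complex with two exchanged)
3. complex with two exchanged at the end of maple, in percent of the starting complex charged

The forecast says complex with three exchanged for cedar, complex with one exchanged for maple and 18 % for n. Its ground for maple is “ligand-time exposure roughly matches red”, though at an earlier point on red than the line above.

Maple gives 18.8 %. Cedar's largest share is complex with three exchanged, at 24.9 %. Maple's is starting complex, at 24.9 %, ahead of complex with one exchanged at 16.8 %.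

    complex with two exchanged ⇌ isomer of the product (K = 0.920, k = 0.0140 min⁻¹)
    starting complex + incoming ligand → leaving ligand + complex with one exchanged (k = 0.0770 M⁻¹ min⁻¹)
    complex with one exchanged + incoming ligand → leaving ligand + complex with two exchanged (k = 0.170 M⁻¹ min⁻¹)
    complex with two exchanged + incoming ligand → leaving ligand + complex with three exchanged (k = 0.0870 M⁻¹ min⁻¹)
    complex with two exchanged → over-reaction product (k = 8.00 × 10⁻⁴ min⁻¹)
    complex with three exchanged + incoming ligand → leaving ligand + complex with four exchanged (k = 0.0430 M⁻¹ min⁻¹)

Maple has not come to rest at 8.0 h. Its mean ligand, taken from the states at the start, 4.00 h and 8.00 h, is 64.1 % of the charge, so its exposure is nearer 308 mM·h. At 8.00 h in maple, complex with two exchanged stands at 18.8 %, and its net making runs at 1.06 times its net removal. Yet at 80.0 h it stands at 3.90 %, with over-reaction product at 39.6 % and incoming ligand at 0.911 %.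

The neighbour of maple with 0.620 equiv has a charged exposure of 119 mM·h, close to teal at 1.50 h (112 mM·h), which reads 6 %. That neighbour gives 4.31 %.

Readings and results stem from a simulated flask with made-up constants, noise included.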